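## Retrosynthetic overview

1. The feature is in the dihydrofuran ring O1–C2–C3–C3a–C7a: C3 carries both the benzoate ring carbon C3a and the oxygenated methylene C9, with the C2 aryl group trans. This is the pattern left when a C3a aryl radical adds 5-exo to a C3=C9 vinyl group and O2 caps C9.
2. After removal of the phenol silyl group, C3–C3a and C9–O are cut: target 11 ⇐ silyl ether 10 ⇐ (S)-configured o-iodoaryl 1-arylallyl ether 8.
3. O1–C2 of 8 is cut: iodophenol 2 plus linear cinnamyl carbonate 6, joined by an iridium-catalysed branched, enantioselective allylic etherification that sets C2.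
4. 2 comes from methyl vanillate 1 by iodination; 6 comes from methyl ferulate 3 by silylation, DIBAL-H reduction and carbonate formation.
5. Ring order: both benzene rings are bought; the dihydrofuran is the only ring made, in step 6.

Key step: step 6

Remarks on the chemistry:
- Benzofuran numbering is used; C9 is the hydroxymethyl carbon.
- The phenol of the cinnamyl half is carried as a triisopropylsilyl ether, chosen over tert-butyldimethylsilyl because step 5 exposes the aryl silyl ether to aryloxide and methoxide.
- L is the binaphthol-derived N,N-bis(1-phenylethyl)phosphoramidite. The (Sa,Sc,Sc) enantiomer is assumed to deliver the (S)-ether, as expected for heteroatom nucleophiles on cinnamyl carbonates; the sense would be checked on the first run and the antipodal ligand used otherwise.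
- Methyl vanillate and methyl ferulate are taken as commercial.

## Route

Step 1
Reactants: 1 methyl vanillate (methyl 4-hydroxy-3-methoxybenzoate)
Product: 2 methyl 4-hydroxy-3-iodo-5-methoxybenzoate
Conditions: NIS (1.05 equiv), TFA (cat.), MeCN, rt
Reagents that add atoms: N-iodosuccinimide, O=C1CCC(=O)N1I
Why: Electrophilic aromatic iodination, in which the phenol (para position blocked) directs ortho and the ester directs meta, both to C5, so a single regioisomer should form.

Step 2
Reactants: 3 methyl ferulate (methyl (E)-3-(4-hydroxy-3-methoxyphenyl)prop-2-enoate)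
Product: 4 methyl (E)-3-[3-methoxy-4-(triisopropylsilyloxy)phenyl]prop-2-enoate
Conditions: TIPSCl, imidazole, DMF, rt
Reagents that add atoms: triisopropylsilyl chloride, CC(C)[Si](Cl)(C(C)C)C(C)C
Why: Imidazole-promoted O-silylation of a phenol, giving a bulky aryl silyl ether that should tolerate the hydride, acylation, aryloxide and radical conditions that follow.

Step 3
Reactants: 4 methyl (E)-3-[3-methoxy-4-(triisopropylsilyloxy)phenyl]prop-2-enoate
Product: 5 (E)-3-[3-methoxy-4-(triisopropylsilyloxy)phenyl]prop-2-en-1-ol
Conditions: DIBAL-H (2.5 equiv), CH2Cl2, −78 °C; aq. Rochelle salt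
Reagents that add atoms: none
Why: DIBAL-H 1,2-reduction of an α,β-unsaturated ester to the allylic alcohol at low temperature, which should leave the E-alkene and the aryl silyl ether untouched.

Step 4
Reactants: 5 (E)-3-[3-methoxy-4-(triisopropylsilyloxy)phenyl]prop-2-en-1-ol
Product: 6 (E)-3-[3-methoxy-4-(triisopropylsilyloxy)phenyl]prop-2-en-1-yl methyl carbonate
Conditions: ClCO2Me, pyridine, CH2Cl2, 0 °C
Reagents that add atoms: methyl chloroformate, COC(=O)Cl
Why: O-acylation of the primary allylic alcohol with a chloroformate installs the carbonate leaving group needed for allyl–iridium formation.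

Step 5
Reactants: 2 methyl 4-hydroxy-3-iodo-5-methoxybenzoate; 6 (E)-3-[3-methoxy-4-(triisopropylsilyloxy)phenyl]prop-2-en-1-yl methyl carbonate
Product: 8 methyl 3-iodo-5-methoxy-4-{(1S)-1-[3-methoxy-4-(triisopropylsilyloxy)phenyl]prop-2-enyloxy}benzoate, via lithium aryloxide 7 (not isolated)
Conditions: 2 (1.5 equiv), LiHMDS, THF, 0 °C; then 6 (1.0 equiv), [Ir(cod)Cl]2 (2 mol%), (Sa,Sc,Sc)-L (4 mol%, pre-activated with n-PrNH2), THF, rt; Et3N-deactivated silica
Reagents that add atoms: none
Why: Iridium-catalysed asymmetric allylic etherification with a cyclometalated Ir–phosphoramidite catalyst, in which the aryloxide attacks the aryl-substituted terminus of the allyl–iridium intermediate to give the branched ether and the ligand selects the face so that C2 is set as S.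

Step 6
Reactants: 8 methyl 3-iodo-5-methoxy-4-{(1S)-1-[3-methoxy-4-(triisopropylsilyloxy)phenyl]prop-2-enyloxy}benzoate
Product: 10 methyl (2S,3R)-3-(hydroxymethyl)-7-methoxy-2-[3-methoxy-4-(triisopropylsilyloxy)phenyl]-2,3-dihydrobenzofuran-5-carboxylate, via hydroperoxide 9 (not isolated)
Conditions: Bu3SnH (slow addition), dry air stream, toluene, 0 °C to rt; then PPh3, rt; aq. KF
Reagents that add atoms: dioxygen (from air), O=O
Why: Tributyltin radical (chain started by O2 acting on the stannane) abstracts iodine from C3a, the σ-aryl radical adds to the internal vinyl carbon to form C3–C3a, the primary C9 radical combines with O2, and the peroxyl radical takes hydrogen from Bu3SnH to give hydroperoxide 9 and carry the chain; PPh3 then reduces 9 to alcohol 10. The closest known reaction type is the tin hydride/air oxygenative cyclisation of o-iodophenyl allyl ethers to 3-(hydroxymethyl)-2,3-dihydrobenzofurans. The dihydrofuran ring closes 5-exo-trig, which for o-allyloxyphenyl radicals is far faster than 6-endo closure, reduction by the stannane or oxygen capture of the aryl radical. C3 is set by substrate control from C2: in the chair-like 5-exo transition state the C2 aryl group lies pseudo-equatorial and anti to the developing C9 methylene, so the 2,3-trans (2S,3R) isomer should dominate while C2 is untouched; any cis isomer would be removed by chromatography. The step needs O2 capture at C9 to beat hydrogen transfer and neophyl-type ring expansion; the unhindered, unstabilised primary radical reacts with O2 at near diffusion rate, and slow stannane addition under a steady air stream keeps the hydride concentration low.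

Step 7
Reactants: 10 methyl (2S,3R)-3-(hydroxymethyl)-7-methoxy-2-[3-methoxy-4-(triisopropylsilyloxy)phenyl]-2,3-dihydrobenzofuran-5-carboxylate
Product: 11 curlignan, methyl (2S,3R)-2-(4-hydroxy-3-methoxyphenyl)-3-(hydroxymethyl)-7-methoxy-2,3-dihydrobenzofuran-5-carboxylate
Conditions: TBAF (1.1 equiv), AcOH (1.1 equiv), THF, 0 °C
Reagents that add atoms: none
Why: Fluoride-mediated cleavage of the aryl O–Si bond, buffered with acetic acid so that the phenol is not left as a free phenoxide, which should leave the methyl ester, the primary alcohol and both stereocentres untouched.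

## Compound list

1 | methyl vanillate (methyl 4-hydroxy-3-methoxybenzoate) | COC(=O)c1ccc(O)c(OC)c1 | starting material
2 | methyl 4-hydroxy-3-iodo-5-methoxybenzoate | COC(=O)c1cc(I)c(O)c(OC)c1 | intermediate
3 | methyl ferulate (methyl (E)-3-(4-hydroxy-3-methoxyphenyl)prop-2-enoate) | COC(=O)/C=C/c1ccc(O)c(OC)c1 | starting material
4 | methyl (E)-3-[3-methoxy-4-(triisopropylsilyloxy)phenyl]prop-2-enoate | COC(=O)/C=C/c1ccc(O[Si](C(C)C)(C(C)C)C(C)C)c(OC)c1 | intermediate
5 | (E)-3-[3-methoxy-4-(triisopropylsilyloxy)phenyl]prop-2-en-1-ol | OC/C=C/c1ccc(O[Si](C(C)C)(C(C)C)C(C)C)c(OC)c1 | intermediate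
6 | (E)-3-[3-methoxy-4-(triisopropylsilyloxy)phenyl]prop-2-en-1-yl methyl carbonate | COC(=O)OC/C=C/c1ccc(O[Si](C(C)C)(C(C)C)C(C)C)c(OC)c1 | intermediate
7 | lithium 2-iodo-6-methoxy-4-(methoxycarbonyl)phenoxide | COC(=O)c1cc(I)c([O-])c(OC)c1.[Li+] | intermediate
8 | methyl 3-iodo-5-methoxy-4-{(1S)-1-[3-methoxy-4-(triisopropylsilyloxy)phenyl]prop-2-enyloxy}benzoate | COC(=O)c1cc(OC)c(O[C@@H](C=C)c2ccc(O[Si](C(C)C)(C(C)C)C(C)C)c(OC)c2)c(I)c1 | intermediate
9 | methyl (2S,3R)-3-(hydroperoxymethyl)-7-methoxy-2-[3-methoxy-4-(triisopropylsilyloxy)phenyl]-2,3-dihydrobenzofuran-5-carboxylate | COC(=O)c1cc(OC)c2c(c1)[C@H](COO)[C@@H](c1ccc(O[Si](C(C)C)(C(C)C)C(C)C)c(OC)c1)O2 | intermediate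
10 | methyl (2S,3R)-3-(hydroxymethyl)-7-methoxy-2-[3-methoxy-4-(triisopropylsilyloxy)phenyl]-2,3-dihydrobenzofuran-5-carboxylate | COC(=O)c1cc(OC)c2c(c1)[C@H](CO)[C@@H](c1ccc(O[Si](C(C)C)(C(C)C)C(C)C)c(OC)c1)O2 | intermediate
11 | curlignan, methyl (2S,3R)-2-(4-hydroxy-3-methoxyphenyl)-3-(hydroxymethyl)-7-methoxy-2,3-dihydrobenzofuran-5-carboxylate | COC(=O)c1cc(OC)c2c(c1)[C@H](CO)[C@@H](c1ccc(O)c(OC)c1)O2 | target

## Step count and risk

Total step count: 7. Longest linear sequence: 6 steps (3 → 4 → 5 → 6 → 8 → 10 → 11; steps 2 to 7).

**Step 6 (radical cyclisation with oxygen capture).** Hydrogen transfer from the stannane to the C9 radical may outrun oxygen capture, peroxyl chemistry may stall the chain or over-oxidise C9, and the trans preference in ring closure may be incomplete. The fallback sets out from 8 and returns at 10. Heating 8 with Bu3SnH and TEMPO in toluene at 70 °C runs the same aryl radical 5-exo closure, but the C9 radical is caught by the persistent nitroxide instead of O2. This gives the TEMPO alkoxyamine methyl (2S,3R)-7-methoxy-2-[3-methoxy-4-(triisopropylsilyloxy)phenyl]-3-[(2,2,6,6-tetramethylpiperidin-1-yl)oxymethyl]-2,3-dihydrobenzofuran-5-carboxylate F1. Zinc dust in AcOH–THF–H2O at 60 °C then cleaves the N–O bond to give 10.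

**Step 5 (iridium-catalysed etherification).** The di-ortho-substituted, weakly basic aryloxide may capture the allyl–iridium intermediate slowly. The product, an electron-rich benzylic ether of a good aryloxide leaving group, may re-ionise on the catalyst, drifting to the linear ether and losing enantiomeric purity. The fallback sets out from 6 and returns at 8, separating the asymmetric step from the aryl ether formation.
- The same Ir/L catalyst with KHCO3 as a small oxygen nucleophile (allylic hydroxylation) should give (1S)-1-[3-methoxy-4-(triisopropylsilyloxy)phenyl]prop-2-en-1-ol F2.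
- n-BuLi then Boc2O in THF at −78 °C converts it into tert-butyl (1S)-1-[3-methoxy-4-(triisopropylsilyloxy)phenyl]prop-2-en-1-yl carbonate F3, used without chromatography.
- [Cp*Ru(MeCN)3]PF6 (cat.) with phenol 2 and K2CO3 in acetone at rt, a branched-selective allylic etherification that proceeds with retention of configuration, then gives 8.

**Step 7 (desilylation).** The phenoxide released by fluoride in an aprotic medium may open the dihydrofuran at C2–O1 through a p-quinone methide, eroding trans purity at C2 or leading on to stilbene-type elimination. The fallback sets out from 10 and returns at 11. Ac2O, pyridine and DMAP acetylate the C9 alcohol, and CsF added to the same flask cleaves the silyl ether while the phenoxide is acetylated as it forms. This gives the diacetate methyl (2S,3R)-3-(acetoxymethyl)-2-(4-acetoxy-3-methoxyphenyl)-7-methoxy-2,3-dihydrobenzofuran-5-carboxylate F4. Catalytic K2CO3 in MeOH at 0 °C then removes both acetates by transesterification in a protic medium, where the solvated phenoxide is far less prone to ring opening, giving 11.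

## Further compounds

F1 | step 6 | methyl (2S,3R)-7-methoxy-2-[3-methoxy-4-(triisopropylsilyloxy)phenyl]-3-[(2,2,6,6-tetramethylpiperidin-1-yl)oxymethyl]-2,3-dihydrobenzofuran-5-carboxylate | COC(=O)c1cc(OC)c2c(c1)[C@H](CON1C(C)(C)CCCC1(C)C)[C@@H](c1ccc(O[Si](C(C)C)(C(C)C)C(C)C)c(OC)c1)O2
F2 | step 5 | (1S)-1-[3-methoxy-4-(triisopropylsilyloxy)phenyl]prop-2-en-1-ol | O[C@@H](C=C)c1ccc(O[Si](C(C)C)(C(C)C)C(C)C)c(OC)c1
F3 | step 5 | tert-butyl (1S)-1-[3-methoxy-4-(triisopropylsilyloxy)phenyl]prop-2-en-1-yl carbonate | CC(C)(C)OC(=O)O[C@@H](C=C)c1ccc(O[Si](C(C)C)(C(C)C)C(C)C)c(OC)c1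
F4 | step 7 | methyl (2S,3R)-3-(acetoxymethyl)-2-(4-acetoxy-3-methoxyphenyl)-7-methoxy-2,3-dihydrobenzofuran-5-carboxylate | COC(=O)c1cc(OC)c2c(c1)[C@H](COC(C)=O)[C@@H](c1ccc(OC(C)=O)c(OC)c1)O2
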